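**Retrosynthetic overview**
- The target (25) is the tri-O-demethylated form of bis-coumarin 23. Unit A is the 7-hydroxy-6-aryloxy coumarin and unit B is the 5-aryloxy-6,7-dihydroxy coumarin.
- Each pyranone ring is cut at C3–C4: an intermolecular Knoevenagel (aldol-type) condensation of diethyl malonate with a salicylaldehyde, then lactonisation, with the 3-carboxyl groups removed at the end.
- The diaryl ether comes from an SNAr reaction of the hindered phenol 6 with 1-fluoro-2-methoxy-4-nitrobenzene. The nitro group is then converted to OH and the ring ortho-formylated to give the second salicylaldehyde.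
- Phenol 6 comes from 3,4,5-trimethoxyphenol by methylation, Vilsmeier formylation and chelation-controlled mono-demethylation.
- Both benzene rings are bought. The pyranone ring of unit B is closed first (step 6), the pyranone ring of unit A second (step 10).

Assumption: the target SMILES has no stereocentre and no stereogenic double bond, so it is achiral and no stereocontrol is needed.

**Route**

Step 1
Reactants: 1 3,4,5-trimethoxyphenol
Product: 2 1,2,3,5-tetramethoxybenzene
Conditions: MeI, K2CO3, acetone, reflux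
Reagents that add atoms: iodomethane, CI
Why: Williamson O-methylation (SN2) of the phenoxide gives the symmetric tetramethyl ether.

Step 2
Reactants: 2 1,2,3,5-tetramethoxybenzene
Product: 4 2,3,4,6-tetramethoxybenzaldehyde, via aryl iminium chloride 3 (not isolated)
Conditions: POCl3, DMF, 0 °C to 60 °C; then ice/H2O
Reagents that add atoms: N,N-dimethylformamide, CN(C)C=O (formyl carbon); water, O (carbonyl oxygen)
Why: Vilsmeier–Haack formylation of a very electron-rich arene whose two free positions are equivalent, so only one aldehyde can form.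

Step 3
Reactants: 4 2,3,4,6-tetramethoxybenzaldehyde
Product: 6 2-hydroxy-3,4,6-trimethoxybenzaldehyde, via dichloroaluminium phenoxide 5 (not isolated)
Conditions: AlCl3 (1.1 equiv), CH2Cl2, 0 °C to rt; then 1 M HCl
Reagents that add atoms: none
Why: Chelation-controlled Lewis-acid demethylation ortho to the carbonyl, which removes the buttressed 2-methoxy group (flanked by CHO and 3-OMe) in preference to the 6-methoxy group, as is established for the corresponding acetophenone.

Step 4
Reactants: 6 2-hydroxy-3,4,6-trimethoxybenzaldehyde; 7 1-fluoro-2-methoxy-4-nitrobenzene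
Product: 8 3,4,6-trimethoxy-2-(2-methoxy-4-nitrophenoxy)benzaldehyde
Conditions: K2CO3, DMF, 90 °C
Reagents that add atoms: none
Why: Nucleophilic aromatic substitution (SNAr) of the fluoride para to the nitro group, a reaction that tolerates a doubly ortho-substituted phenoxide.

Step 5
Reactants: 8 3,4,6-trimethoxy-2-(2-methoxy-4-nitrophenoxy)benzaldehyde
Product: 10 6-hydroxy-3,4-dimethoxy-2-(2-methoxy-4-nitrophenoxy)benzaldehyde, via dichloroboron aryloxide 9 (not isolated)
Conditions: BCl3 (1.5 equiv), CH2Cl2, -78 °C to 0 °C; then H2O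
Reagents that add atoms: none
Why: BCl3 chelation-controlled demethylation cleaves only the one methoxy group that is ortho to the formyl group and leaves the other aryl methyl ethers and the diaryl ether intact.

Step 6
Reactants: 10 6-hydroxy-3,4-dimethoxy-2-(2-methoxy-4-nitrophenoxy)benzaldehyde; 11 diethyl malonate
Product: 13 ethyl 6,7-dimethoxy-5-(2-methoxy-4-nitrophenoxy)-2-oxo-2H-chromene-3-carboxylate, via arylidene malonate 12 (not isolated)
Conditions: piperidine (cat.), AcOH (cat.), EtOH, reflux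
Reagents that add atoms: none
Why: Knoevenagel condensation (amine-catalysed aldol-type addition of the malonate carbanion to the aldehyde, then dehydration) joins the two fragments at the future C3–C4 bond, and the ortho-hydroxyl lactonises onto one ester to close the pyranone of unit B; no stereocentre is formed.

Step 7
Reactants: 13 ethyl 6,7-dimethoxy-5-(2-methoxy-4-nitrophenoxy)-2-oxo-2H-chromene-3-carboxylate
Product: 14 ethyl 5-(4-amino-2-methoxyphenoxy)-6,7-dimethoxy-2-oxo-2H-chromene-3-carboxylate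
Conditions: Fe powder, NH4Cl, EtOH/H2O, 75 °C
Reagents that add atoms: none
Why: Béchamp-type metal reduction of the nitro group under near-neutral conditions spares the conjugated C=C, the ester and the lactone.

Step 8
Reactants: 14 ethyl 5-(4-amino-2-methoxyphenoxy)-6,7-dimethoxy-2-oxo-2H-chromene-3-carboxylate
Product: 16 ethyl 5-(4-hydroxy-2-methoxyphenoxy)-6,7-dimethoxy-2-oxo-2H-chromene-3-carboxylate, via arenediazonium hydrogensulfate 15 (not isolated)
Conditions: NaNO2, H2SO4, AcOH/H2O, 0 °C; then Cu(NO3)2, Cu2O, H2O, rt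
Reagents that add atoms: water, O
Why: Diazotisation followed by copper-mediated hydroxy-dediazoniation (Sandmeyer-type) at room temperature replaces the amino group by OH without heating the diazonium salt.

Step 9
Reactants: 16 ethyl 5-(4-hydroxy-2-methoxyphenoxy)-6,7-dimethoxy-2-oxo-2H-chromene-3-carboxylate
Product: 18 ethyl 5-(5-formyl-4-hydroxy-2-methoxyphenoxy)-6,7-dimethoxy-2-oxo-2H-chromene-3-carboxylate, via hydroxymethyl phenol 17 (not isolated)
Conditions: MgCl2, Et3N, paraformaldehyde, THF, reflux; then 1 M HCl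
Reagents that add atoms: formaldehyde (from paraformaldehyde), C=O
Why: Casnati–Skattebøl magnesium-mediated ortho-formylation reacts only ortho to the free phenol and takes the less hindered ortho site (para to OMe, not the one between OH and OMe).

Step 10
Reactants: 18 ethyl 5-(5-formyl-4-hydroxy-2-methoxyphenoxy)-6,7-dimethoxy-2-oxo-2H-chromene-3-carboxylate; 11 diethyl malonate
Product: 20 ethyl 5-{[3-(ethoxycarbonyl)-7-methoxy-2-oxo-2H-chromen-6-yl]oxy}-6,7-dimethoxy-2-oxo-2H-chromene-3-carboxylate, via arylidene malonate 19 (not isolated)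
Conditions: piperidine (cat.), AcOH (cat.), EtOH, reflux
Reagents that add atoms: none
Why: A second Knoevenagel condensation and lactonisation, now on an unhindered electron-rich salicylaldehyde, closes the pyranone of unit A.

Step 11
Reactants: 20 ethyl 5-{[3-(ethoxycarbonyl)-7-methoxy-2-oxo-2H-chromen-6-yl]oxy}-6,7-dimethoxy-2-oxo-2H-chromene-3-carboxylate
Product: 22 5-[(3-carboxy-7-methoxy-2-oxo-2H-chromen-6-yl)oxy]-6,7-dimethoxy-2-oxo-2H-chromene-3-carboxylic acid, via dilithium dicarboxylate 21 (not isolated)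
Conditions: LiOH, THF/H2O, rt; then 1 M HCl
Reagents that add atoms: lithium hydroxide, [Li+].[OH-] (carboxyl OH oxygen)
Why: Ester saponification; any lactone opened by hydroxide re-closes on acidification because a carboxyl group always sits cis to the phenol.

Step 12
Reactants: 22 5-[(3-carboxy-7-methoxy-2-oxo-2H-chromen-6-yl)oxy]-6,7-dimethoxy-2-oxo-2H-chromene-3-carboxylic acid
Product: 23 6,7-dimethoxy-5-[(7-methoxy-2-oxo-2H-chromen-6-yl)oxy]-2H-chromen-2-one
Conditions: Cu powder, quinoline, 200 °C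
Reagents that add atoms: none
Why: Copper/quinoline protodecarboxylation is the classical way to remove the 3-carboxyl group of coumarin-3-carboxylic acids, and aryl methyl ethers, the diaryl ether and the lactones survive it.

Step 13
Reactants: 23 6,7-dimethoxy-5-[(7-methoxy-2-oxo-2H-chromen-6-yl)oxy]-2H-chromen-2-one
Product: 25 6,7-dihydroxy-5-[(7-hydroxy-2-oxo-2H-chromen-6-yl)oxy]-2H-chromen-2-one, via bromoboron aryloxide 24 (not isolated)
Conditions: BBr3 (8 equiv), CH2Cl2, -78 °C to rt; then H2O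
Reagents that add atoms: none
Why: BBr3 ether cleavage (bromide attacks the methyl group of the boron-complexed ether) removes all three methyl groups and does not cleave the aryl–O–aryl bond or the lactones.

**Compound list**
1 | 3,4,5-trimethoxyphenol | COc1cc(O)cc(OC)c1OC | starting material
2 | 1,2,3,5-tetramethoxybenzene | COc1cc(OC)c(OC)c(OC)c1 | intermediate
3 | N-methyl-N-[(2,3,4,6-tetramethoxyphenyl)methylidene]methanaminium chloride | COc1cc(OC)c(C=[N+](C)C)c(OC)c1OC.[Cl-] | intermediate (not isolated)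
4 | 2,3,4,6-tetramethoxybenzaldehyde | COc1cc(OC)c(C=O)c(OC)c1OC | intermediate
5 | dichloro(2-formyl-3,5,6-trimethoxyphenoxy)alumane | COc1cc(OC)c(C=O)c(O[Al](Cl)Cl)c1OC | intermediate (not isolated)
6 | 2-hydroxy-3,4,6-trimethoxybenzaldehyde | COc1cc(OC)c(C=O)c(O)c1OC | intermediate
7 | 1-fluoro-2-methoxy-4-nitrobenzene | COc1cc(ccc1F)[N+](=O)[O-] | starting material
8 | 3,4,6-trimethoxy-2-(2-methoxy-4-nitrophenoxy)benzaldehyde | COc1cc(OC)c(C=O)c(Oc2ccc(cc2OC)[N+](=O)[O-])c1OC | intermediate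
9 | dichloro[2-formyl-4,5-dimethoxy-3-(2-methoxy-4-nitrophenoxy)phenoxy]borane | COc1cc(OB(Cl)Cl)c(C=O)c(Oc2ccc(cc2OC)[N+](=O)[O-])c1OC | intermediate (not isolated)
10 | 6-hydroxy-3,4-dimethoxy-2-(2-methoxy-4-nitrophenoxy)benzaldehyde | COc1cc(O)c(C=O)c(Oc2ccc(cc2OC)[N+](=O)[O-])c1OC | intermediate
11 | diethyl malonate | CCOC(=O)CC(=O)OCC | starting material
12 | diethyl 2-{[6-hydroxy-3,4-dimethoxy-2-(2-methoxy-4-nitrophenoxy)phenyl]methylidene}propanedioate | COc1cc(O)c(C=C(C(=O)OCC)C(=O)OCC)c(Oc2ccc(cc2OC)[N+](=O)[O-])c1OC | intermediate (not isolated)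
13 | ethyl 6,7-dimethoxy-5-(2-methoxy-4-nitrophenoxy)-2-oxo-2H-chromene-3-carboxylate | CCOC(=O)c1cc2c(Oc3ccc(cc3OC)[N+](=O)[O-])c(OC)c(OC)cc2oc1=O | intermediate
14 | ethyl 5-(4-amino-2-methoxyphenoxy)-6,7-dimethoxy-2-oxo-2H-chromene-3-carboxylate | CCOC(=O)c1cc2c(Oc3ccc(N)cc3OC)c(OC)c(OC)cc2oc1=O | intermediate
15 | 4-{[3-(ethoxycarbonyl)-6,7-dimethoxy-2-oxo-2H-chromen-5-yl]oxy}-3-methoxybenzenediazonium hydrogensulfate | CCOC(=O)c1cc2c(Oc3ccc(cc3OC)[N+]#N)c(OC)c(OC)cc2oc1=O.OS(=O)(=O)[O-] | intermediate (not isolated)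
16 | ethyl 5-(4-hydroxy-2-methoxyphenoxy)-6,7-dimethoxy-2-oxo-2H-chromene-3-carboxylate | CCOC(=O)c1cc2c(Oc3ccc(O)cc3OC)c(OC)c(OC)cc2oc1=O | intermediate
17 | ethyl 5-[4-hydroxy-5-(hydroxymethyl)-2-methoxyphenoxy]-6,7-dimethoxy-2-oxo-2H-chromene-3-carboxylate (present as its magnesium phenoxide) | CCOC(=O)c1cc2c(Oc3cc(CO)c(O)cc3OC)c(OC)c(OC)cc2oc1=O | intermediate (not isolated)
18 | ethyl 5-(5-formyl-4-hydroxy-2-methoxyphenoxy)-6,7-dimethoxy-2-oxo-2H-chromene-3-carboxylate | CCOC(=O)c1cc2c(Oc3cc(C=O)c(O)cc3OC)c(OC)c(OC)cc2oc1=O | intermediate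
19 | diethyl 2-[(5-{[3-(ethoxycarbonyl)-6,7-dimethoxy-2-oxo-2H-chromen-5-yl]oxy}-2-hydroxy-4-methoxyphenyl)methylidene]propanedioate | CCOC(=O)c1cc2c(Oc3cc(C=C(C(=O)OCC)C(=O)OCC)c(O)cc3OC)c(OC)c(OC)cc2oc1=O | intermediate (not isolated)
20 | ethyl 5-{[3-(ethoxycarbonyl)-7-methoxy-2-oxo-2H-chromen-6-yl]oxy}-6,7-dimethoxy-2-oxo-2H-chromene-3-carboxylate | CCOC(=O)c1cc2c(Oc3cc4cc(C(=O)OCC)c(=O)oc4cc3OC)c(OC)c(OC)cc2oc1=O | intermediate
21 | dilithium 5-[(3-carboxylato-7-methoxy-2-oxo-2H-chromen-6-yl)oxy]-6,7-dimethoxy-2-oxo-2H-chromene-3-carboxylate | [Li+].[Li+].[O-]C(=O)c1cc2c(Oc3cc4cc(C([O-])=O)c(=O)oc4cc3OC)c(OC)c(OC)cc2oc1=O | intermediate (not isolated)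
22 | 5-[(3-carboxy-7-methoxy-2-oxo-2H-chromen-6-yl)oxy]-6,7-dimethoxy-2-oxo-2H-chromene-3-carboxylic acid | OC(=O)c1cc2c(Oc3cc4cc(C(O)=O)c(=O)oc4cc3OC)c(OC)c(OC)cc2oc1=O | intermediate
23 | 6,7-dimethoxy-5-[(7-methoxy-2-oxo-2H-chromen-6-yl)oxy]-2H-chromen-2-one | COc1cc2oc(=O)ccc2cc1Oc1c(OC)c(OC)cc2oc(=O)ccc12 | intermediate
24 | boron aryloxide of 25 (7-O-dibromoboryl on unit A, cyclic 6,7-O,O-bromoboronate on unit B) | BrB(Br)Oc1cc2oc(=O)ccc2cc1Oc1c2OB(Br)Oc2cc2oc(=O)ccc12 | intermediate (not isolated)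
25 | 6,7-dihydroxy-5-[(7-hydroxy-2-oxo-2H-chromen-6-yl)oxy]-2H-chromen-2-one | O=c1ccc2cc(Oc3c(O)c(O)cc4oc(=O)ccc34)c(O)cc2o1 | target

**Totals**
Total step count: 13. Longest linear sequence: 13 steps (1 to 25).

**The three steps most likely to fail, with fallbacks**

Step 3 (regioselective mono-demethylation). If AlCl3 gives the wrong phenol or a mixture, the fallback sets out from 1 and fixes the regiochemistry by construction. Magnesium-mediated ortho-formylation of the symmetric phenol 1 (MgCl2, Et3N, paraformaldehyde) gives 6-hydroxy-2,3,4-trimethoxybenzaldehyde F1. Tosylation (TsCl, K2CO3, acetone) gives 2-formyl-3,4,5-trimethoxyphenyl 4-methylbenzenesulfonate F2. BCl3 then removes the only methoxy group ortho to the formyl group and gives 2-formyl-3-hydroxy-4,5-dimethoxyphenyl 4-methylbenzenesulfonate F3. SNAr with 7 (K2CO3, DMF) gives 2-formyl-4,5-dimethoxy-3-(2-methoxy-4-nitrophenoxy)phenyl 4-methylbenzenesulfonate F4. Cleavage of the sulfonate with KOH in MeOH comes back to the route at 10.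

Step 8 (hydroxy-dediazoniation). If azo coupling or reduction lowers the yield, the fallback sets out from 14 and goes through a C–B bond. Sandmeyer-type borylation (tert-butyl nitrite, bis(pinacolato)diboron, MeCN, rt) gives ethyl 6,7-dimethoxy-5-[2-methoxy-4-(4,4,5,5-tetramethyl-1,3,2-dioxaborolan-2-yl)phenoxy]-2-oxo-2H-chromene-3-carboxylate F5. Oxidation of the boronate with H2O2 in THF/pH 7 buffer (NaH2PO4/Na2HPO4) comes back to the route at 16.

Step 12 (double thermal decarboxylation). If the diacid chars at 200 °C, the fallback sets out from 22 and uses addition–decarboxylation–elimination in water. Refluxing aqueous NaHSO3 adds bisulfite at C4 of both coumarin-3-carboxylic acids, and the now saturated malonic-type acids lose CO2 at 100 °C. This gives disodium 6,7-dimethoxy-5-[(7-methoxy-2-oxo-4-sulfonatochroman-6-yl)oxy]-2-oxochromane-4-sulfonate F6 as a mixture of diastereomers. Aqueous NaOH then HCl eliminates sulfite (E1cB), re-lactonises and comes back to the route at 23.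

**Further compounds**
F1 | step 3 | 6-hydroxy-2,3,4-trimethoxybenzaldehyde | COc1cc(O)c(C=O)c(OC)c1OC
F2 | step 3 | 2-formyl-3,4,5-trimethoxyphenyl 4-methylbenzenesulfonate | COc1cc(OS(=O)(=O)c2ccc(C)cc2)c(C=O)c(OC)c1OC
F3 | step 3 | 2-formyl-3-hydroxy-4,5-dimethoxyphenyl 4-methylbenzenesulfonate | COc1cc(OS(=O)(=O)c2ccc(C)cc2)c(C=O)c(O)c1OC
F4 | step 3 | 2-formyl-4,5-dimethoxy-3-(2-methoxy-4-nitrophenoxy)phenyl 4-methylbenzenesulfonate | COc1cc(OS(=O)(=O)c2ccc(C)cc2)c(C=O)c(Oc2ccc(cc2OC)[N+](=O)[O-])c1OC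
F5 | step 8 | ethyl 6,7-dimethoxy-5-[2-methoxy-4-(4,4,5,5-tetramethyl-1,3,2-dioxaborolan-2-yl)phenoxy]-2-oxo-2H-chromene-3-carboxylate | CCOC(=O)c1cc2c(Oc3ccc(cc3OC)B3OC(C)(C)C(C)(C)O3)c(OC)c(OC)cc2oc1=O
F6 | step 12 | disodium 6,7-dimethoxy-5-[(7-methoxy-2-oxo-4-sulfonatochroman-6-yl)oxy]-2-oxochromane-4-sulfonate (mixture of diastereomers) | [Na+].[Na+].COc1cc2OC(=O)CC(c2cc1Oc1c(OC)c(OC)cc2OC(=O)CC(c12)S([O-])(=O)=O)S([O-])(=O)=O
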